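**Retrosynthetic overview**
- The two phenols are unmasked last, by hydrogenolysis of two aryl benzyl ethers.
- The tetrahydrofuran, the only ring that is built, is cut at C3–C4 and at O1–C5. This is a formal (3+2) annulation of an α-silyloxy aldehyde (O1–C2–C3) with a silyl dienol ether (C4–C5, carrying C6, C7 and the aryl ketone ring).
- Enabling feature: the ring oxygen O1 is β and the C3 hydroxyl is δ to the C7 aryl ketone. C3–C4–C5–C6–C7 is therefore the retron of a vinylogous aldol addition followed by oxa-conjugate addition, and O1–C2–C3 is an α-oxy aldehyde.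
- C2 is bought in methyl (R)-glycidate. C3 and C5 are relayed from it in the key step (chelation control, then cis-2,5 ring closure through the silylated oxygen).
- Both aryl rings come from one aryl bromide: its Grignard reagent opens the epoxide under copper catalysis to give the aldehyde arm, and its aryllithium adds to crotonaldehyde, followed by oxidation and silylation, to give the dienol ether.

Key step: step 7

Remark: bromide 1 is taken as a commercial compound. Ring atoms are numbered O1, C2 (benzyl-bearing), C3 (carbinol), C4, C5 (bearing the arm C6H2–C7(=O)–aryl).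

**Step 1**
Reactants: 1 1-(benzyloxy)-4-bromo-2-methoxybenzene, 2 methyl (2R)-oxirane-2-carboxylate
Product: 4 methyl (2R)-3-[4-(benzyloxy)-3-methoxyphenyl]-2-hydroxypropanoate, via arylmagnesium bromide 3 (not isolated)
Conditions: Mg, THF, 50 °C; then added to 2, CuBr·SMe2 (10 mol %), THF, −40 → −20 °C; aq. NH4Cl
Reagents that add atoms: none
Why: Copper-catalysed opening of the glycidic ester by the aryl Grignard reagent (SN2 at the unsubstituted epoxide carbon) should leave the ester and the stereocentre untouched, so the configuration of 2 becomes C2 of the target.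

**Step 2**
Reactants: 4 methyl (2R)-3-[4-(benzyloxy)-3-methoxyphenyl]-2-hydroxypropanoate
Product: 5 methyl (2R)-3-[4-(benzyloxy)-3-methoxyphenyl]-2-[(triethylsilyl)oxy]propanoate
Conditions: TESCl, imidazole, DMF, 0 °C → rt
Reagents that add atoms: chlorotriethylsilane (TESCl), CC[Si](Cl)(CC)CC
Why: Silyl ether formation under mild base should not epimerise the α-oxy ester, and the small triethylsilyl group is chosen because it must later allow chelation and leave from oxygen.

**Step 3**
Reactants: 5 methyl (2R)-3-[4-(benzyloxy)-3-methoxyphenyl]-2-[(triethylsilyl)oxy]propanoate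
Product: 6 (2R)-3-[4-(benzyloxy)-3-methoxyphenyl]-2-[(triethylsilyl)oxy]propanal
Conditions: iBu2AlH (1.1 equiv), CH2Cl2, −78 °C; aq. KNaC4H4O6 work-up; used crude
Reagents that add atoms: none
Why: Partial reduction of an α-silyloxy ester with iBu2AlH at −78 °C should stop at the aldehyde through a stable tetrahedral aluminium hemiacetal, and immediate use of the crude aldehyde avoids epimerisation at C2.

**Step 4**
Reactants: 1 1-(benzyloxy)-4-bromo-2-methoxybenzene, 7 (2E)-but-2-enal
Product: 9 (2E)-1-[4-(benzyloxy)-3-methoxyphenyl]but-2-en-1-ol (racemic), via aryllithium 8 (not isolated)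
Conditions: n-BuLi (1.05 equiv), THF, −78 °C; then 7, THF, −78 → −40 °C; aq. NH4Cl
Reagents that add atoms: none
Why: Bromine–lithium exchange at −78 °C should give the aryllithium cleanly, and this hard nucleophile should add to the enal carbonyl in 1,2-fashion; the new carbinol centre is racemic and is removed by the oxidation in step 5.

**Step 5**
Reactants: 9 (2E)-1-[4-(benzyloxy)-3-methoxyphenyl]but-2-en-1-ol
Product: 10 (2E)-1-[4-(benzyloxy)-3-methoxyphenyl]but-2-en-1-one
Conditions: MnO2 (10 equiv), CH2Cl2, rt
Reagents that add atoms: none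
Why: MnO2 oxidation of a doubly activated (allylic and benzylic) alcohol should give the aryl enone without touching the benzyl ether.

**Step 6**
Reactants: 10 (2E)-1-[4-(benzyloxy)-3-methoxyphenyl]but-2-en-1-one
Product: 11 {[(1Z)-1-[4-(benzyloxy)-3-methoxyphenyl]buta-1,3-dien-1-yl]oxy}(tert-butyl)dimethylsilane
Conditions: TBSOTf (1.2 equiv), Et3N (2 equiv), CH2Cl2, 0 °C; filtered through basic alumina, used directly
Reagents that add atoms: tert-butyldimethylsilyl trifluoromethanesulfonate (TBSOTf), CC(C)(C)[Si](C)(C)OS(=O)(=O)C(F)(F)F
Why: Soft enolisation (O-silylation of the enone, then γ-deprotonation by Et3N) should give the conjugated silyl dienol ether, and because the aryl ketone has no other enolisable position only this dienol ether can form.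

**Step 7**
Reactants: 6 (2R)-3-[4-(benzyloxy)-3-methoxyphenyl]-2-[(triethylsilyl)oxy]propanal, 11 {[(1Z)-1-[4-(benzyloxy)-3-methoxyphenyl]buta-1,3-dien-1-yl]oxy}(tert-butyl)dimethylsilane
Product: 13 2-{(2R,4R,5R)-5-[4-(benzyloxy)-3-methoxybenzyl]-4-hydroxyoxolan-2-yl}-1-[4-(benzyloxy)-3-methoxyphenyl]ethan-1-one, via bis-silyl tetrahydrofuran 12 (not isolated)
Conditions: MeAlCl2 (2.5 equiv), CH2Cl2, −78 °C, 6 then 11 (1.5 equiv), −78 → −30 °C; then 1 M aq. HCl, THF, 0 °C → rt
Reagents that add atoms: none
Why: Proposed new method: MeAlCl2 should hold aldehyde 6 as a five-membered chelate between the carbonyl oxygen and the small triethylsilyl ether oxygen, and the unsubstituted terminal carbon of dienol ether 11 should add to the face opposite the benzyl group (vinylogous Mukaiyama aldol addition under chelation control), which forms the C3–C4 bond and sets C3 syn to C2. The resulting silyloxyallyl cation (an O-silylated enone) should then be captured at C5 by the silyl ether oxygen in a 5-exo-trig closure that forms the O1–C5 bond, after which the triethylsilyl group passes from the oxonium ion to the C3 oxygen or to chloride and the ketone stays masked as the enol ether of 12 until the acidic work-up frees the ketone and the C3 hydroxyl. The closest known reaction type is the Lewis acid promoted formal (3+2) annulation of α-triethylsilyloxy aldehydes with styrenes and allylsilanes, in which the silyl ether oxygen closes onto a benzylic or β-silyl cation; the cation of a vinylogous Mukaiyama addition has not been used in this role. C5 is set in the ring closure: the silyl group on the attacking oxygen should sit anti to the C2 benzyl group and the C5 side chain anti to silicon, the known preference of ether-oxygen cyclisations for cis-2,5-tetrahydrofurans, so that all three substituents end on one face. The step needs γ- over α-attack of the dienol ether, chelation over Felkin-type addition, and ring closure before the cation loses its silyl group; these are meant to be secured by the free terminal CH2 of 11, by the small silyl ether paired with the strongly chelating aluminium Lewis acid, and by the bulky tert-butyldimethylsilyl group on the cation.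

**Step 8**
Reactants: 13 2-{(2R,4R,5R)-5-[4-(benzyloxy)-3-methoxybenzyl]-4-hydroxyoxolan-2-yl}-1-[4-(benzyloxy)-3-methoxyphenyl]ethan-1-one
Product: 14 renealtin A, 2-[(2R,4R,5R)-4-hydroxy-5-(4-hydroxy-3-methoxybenzyl)oxolan-2-yl]-1-(4-hydroxy-3-methoxyphenyl)ethan-1-one
Conditions: H2 (1 atm), Pd/C (10 wt %), EtOAc, rt
Reagents that add atoms: none
Why: Hydrogenolysis of the two aryl benzyl ethers under neutral conditions should leave the electron-rich aryl ketone, the β-alkoxy ketone and the three stereocentres untouched.

**Compound list**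
1 | 1-(benzyloxy)-4-bromo-2-methoxybenzene | COc1cc(Br)ccc1OCc1ccccc1 | starting material
2 | methyl (2R)-oxirane-2-carboxylate (methyl (R)-glycidate) | COC(=O)[C@H]1CO1 | starting material
3 | [4-(benzyloxy)-3-methoxyphenyl]magnesium bromide (not isolated) | COc1cc([Mg]Br)ccc1OCc1ccccc1 | intermediate
4 | methyl (2R)-3-[4-(benzyloxy)-3-methoxyphenyl]-2-hydroxypropanoate | COC(=O)[C@H](O)Cc1ccc(OCc2ccccc2)c(OC)c1 | intermediate
5 | methyl (2R)-3-[4-(benzyloxy)-3-methoxyphenyl]-2-[(triethylsilyl)oxy]propanoate | COC(=O)[C@H](O[Si](CC)(CC)CC)Cc1ccc(OCc2ccccc2)c(OC)c1 | intermediate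
6 | (2R)-3-[4-(benzyloxy)-3-methoxyphenyl]-2-[(triethylsilyl)oxy]propanal | O=C[C@H](O[Si](CC)(CC)CC)Cc1ccc(OCc2ccccc2)c(OC)c1 | intermediate
7 | (2E)-but-2-enal (crotonaldehyde) | C/C=C/C=O | starting material
8 | [4-(benzyloxy)-3-methoxyphenyl]lithium (not isolated) | COc1cc([Li])ccc1OCc1ccccc1 | intermediate
9 | (2E)-1-[4-(benzyloxy)-3-methoxyphenyl]but-2-en-1-ol (racemic) | C/C=C/C(O)c1ccc(OCc2ccccc2)c(OC)c1 | intermediate
10 | (2E)-1-[4-(benzyloxy)-3-methoxyphenyl]but-2-en-1-one | C/C=C/C(=O)c1ccc(OCc2ccccc2)c(OC)c1 | intermediate
11 | {[(1Z)-1-[4-(benzyloxy)-3-methoxyphenyl]buta-1,3-dien-1-yl]oxy}(tert-butyl)dimethylsilane | C=C/C=C(\O[Si](C)(C)C(C)(C)C)c1ccc(OCc2ccccc2)c(OC)c1 | intermediate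
12 | (2R,3R,5R)-2-[4-(benzyloxy)-3-methoxybenzyl]-5-[(Z)-2-[4-(benzyloxy)-3-methoxyphenyl]-2-(tert-butyldimethylsilyloxy)ethenyl]-3-(triethylsilyloxy)tetrahydrofuran (not isolated) | COc1cc(C[C@H]2O[C@@H](/C=C(\O[Si](C)(C)C(C)(C)C)c3ccc(OCc4ccccc4)c(OC)c3)C[C@H]2O[Si](CC)(CC)CC)ccc1OCc1ccccc1 | intermediate
13 | 2-{(2R,4R,5R)-5-[4-(benzyloxy)-3-methoxybenzyl]-4-hydroxyoxolan-2-yl}-1-[4-(benzyloxy)-3-methoxyphenyl]ethan-1-one (di-O-benzylrenealtin A, all-cis ring) | COc1cc(C[C@H]2O[C@@H](CC(=O)c3ccc(OCc4ccccc4)c(OC)c3)C[C@H]2O)ccc1OCc1ccccc1 | intermediate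
14 | renealtin A, 2-[(2R,4R,5R)-4-hydroxy-5-(4-hydroxy-3-methoxybenzyl)oxolan-2-yl]-1-(4-hydroxy-3-methoxyphenyl)ethan-1-one | COc1cc(C[C@H]2O[C@@H](CC(=O)c3ccc(O)c(OC)c3)C[C@H]2O)ccc1O | target

**Total step count:** 8
**Longest linear sequence:** 5 steps (steps 1, 2, 3, 7, 8; the dienol ether branch, steps 4, 5, 6, 7, 8, is equally long)

**Steps most likely to fail**

1. Step 7 (proposed new method). Three processes may go wrong:
   - the cascade may stop after the carbon–carbon bond formation, if the silyloxyallyl cation loses its silyl group before the ether oxygen closes the ring;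
   - chelation by the silyl ether may be incomplete, so that Felkin-type addition erodes the selectivity at C3;
   - the ring closure may show poor facial selectivity at C5.

2. Step 3. Over-reduction to the primary alcohol and epimerisation of the α-silyloxy aldehyde during isolation may lower yield and enantiomeric purity.

   Fallback; it sets out from 5 and comes back at 6. Compound 5 is reduced fully with iBu2AlH (2.5 equiv) in CH2Cl2 at −78 → 0 °C to (2R)-3-[4-(benzyloxy)-3-methoxyphenyl]-2-[(triethylsilyl)oxy]propan-1-ol F1. Parikh–Doering oxidation (SO3·pyridine, DMSO, iPr2NEt, CH2Cl2, 0 °C) then gives 6 under non-epimerising conditions, for use without chromatography.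

3. Step 8. Reduction of the aryl ketone may compete with benzyl ether cleavage during hydrogenolysis.

   Fallback; it sets out from 13 and comes back at 14. The benzyl ethers are cleaved non-reductively with BCl3 and pentamethylbenzene as cation scavenger in CH2Cl2 at −78 °C, giving 14 directly. No new compound is made (F0).

**Further compounds**
F1 | step 3 | (2R)-3-[4-(benzyloxy)-3-methoxyphenyl]-2-[(triethylsilyl)oxy]propan-1-ol | OC[C@H](O[Si](CC)(CC)CC)Cc1ccc(OCc2ccccc2)c(OC)c1
F0 | step 8 | none | none
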